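Core labels: C1 (quaternary; methyl and 4-methylpent-3-enyl), C2 (CH, prenyl), C3 (CH2), C4 (bridgehead, prenyl), C5 (lactone C=O), O6, C7 (bridgehead; O6 and prenyl), C8 (ketone), C9 (CH, benzoyl), C10 (bridging ketone); the carbocycle is the eight-membered ring C1–C2–C3–C4–C10–C7–C8–C9, the lactone the five-membered ring C4–C5–O6–C7–C10.
Cuts, in retrosynthetic order: C4–prenyl (bridgehead allylation); C8–C9 (aldol, opens the carbocycle); C4–C10 and O6–C5 (Dieckmann and ester, open the lactone); C3–C4 (Wittig); phenyl–carbonyl (Grignard); C1–C2 ([3,3] shift); C7–CH2 of its prenyl group (epoxide opening).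
Forward order: the C1/C2 chain acid is made from a geranyl ester and lengthened by two carbons, then esterified with the C7 hydroxy ester; the lactone ring closes first (Dieckmann, held as the methyl tetronate); the side-chain vinyl becomes the phenyl ketone and C8 the aldehyde; the carbocycle closes second by the C8–C9 aldol; C4 is prenylated and C8 oxidised last.
Enabling feature: once the tetronic acid (ring C4–C5–O6–C7–C10) is deprotonated, C9 (the CH2 of the phenyl ketone) is the only enolisable carbon, C8 is a non-enolisable aldehyde on quaternary C7, C4 stays trigonal so the bridge can form only from the face fixed by C7, and C5 and C10 are switched off as electrophiles.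
Stereochemistry: C1/C2 from a chair Ireland–Claisen rearrangement of the (E)-geranyl ester under a chiral boron controller; C7 from a Sharpless epoxidation; C4 imposed by the bicycle; C9 by equilibration.

Key step: step 21

Assumption: in step 7 the (R,R)-controller is taken, by analogy with related geranyl ester rearrangements, to give the (2R,3S)-acid (the chair analysis fixes only the relative configuration), and the C9 epimer of the target is taken to be the more stable one.

Step 1
Reactants: 1 2-methylidenepropane-1,3-diol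
Product: 2 2-{[(4-methoxybenzyl)oxy]methyl}prop-2-en-1-ol
Conditions: NaH (1.0 equiv), 4-methoxybenzyl chloride (1.0 equiv), Bu4NI (cat.), THF, 0 °C → rt; diol in threefold excess
Reagents that add atoms: 4-methoxybenzyl chloride, ClCc1ccc(OC)cc1
Why: Williamson etherification of one of two equivalent allylic hydroxyls, the excess of diol holding the reaction at the mono-ether; no stereocentre is formed.

Step 2
Reactants: 2 2-{[(4-methoxybenzyl)oxy]methyl}prop-2-en-1-ol
Product: 3 [(2S)-2-{[(4-methoxybenzyl)oxy]methyl}oxiran-2-yl]methanol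
Conditions: Ti(OiPr)4 (10 mol %), L-(+)-diisopropyl tartrate (12 mol %), t-BuOOH (2 equiv), 4 Å molecular sieves, CH2Cl2, −20 °C
Reagents that add atoms: tert-butyl hydroperoxide, CC(C)(C)OO
Why: Sharpless asymmetric epoxidation of a 2-substituted allylic alcohol, in which the titanium complex of the L-(+)-tartrate delivers oxygen to the alkene face that gives the (S)-epoxide; this carbon becomes C7.

Step 3
Reactants: 3 [(2S)-2-{[(4-methoxybenzyl)oxy]methyl}oxiran-2-yl]methanol; 4 (2-methylprop-1-en-1-yl)magnesium bromide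
Product: 5 (2R)-2-{[(4-methoxybenzyl)oxy]methyl}-5-methylhex-4-ene-1,2-diol
Conditions: 4 (3 equiv), CuI (10 mol %), THF, −30 → 0 °C; aq. NH4Cl
Reagents that add atoms: none
Why: Copper-catalysed SN2 opening of the epoxide at its unsubstituted CH2 by the alkenyl Grignard reagent (the first equivalent is consumed by the hydroxyl) builds the prenyl group on C7 and leaves the quaternary stereocentre untouched.

Step 4
Reactants: 5 (2R)-2-{[(4-methoxybenzyl)oxy]methyl}-5-methylhex-4-ene-1,2-diol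
Product: 6 (2S)-2-hydroxy-2-{[(4-methoxybenzyl)oxy]methyl}-5-methylhex-4-enoic acid
Conditions: TEMPO (20 mol %), PhI(OAc)2 (2.5 equiv), MeCN/aq. pH 7 phosphate buffer (1:1), 0 °C → rt
Reagents that add atoms: water, O
Why: Nitroxyl-catalysed oxidation takes the primary alcohol through the aldehyde hydrate to the acid, while the tertiary hydroxyl, the benzyl ether and the trisubstituted alkene are inert to the oxoammonium salt.

Step 5
Reactants: 6 (2S)-2-hydroxy-2-{[(4-methoxybenzyl)oxy]methyl}-5-methylhex-4-enoic acid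
Product: 7 methyl (2S)-2-hydroxy-2-{[(4-methoxybenzyl)oxy]methyl}-5-methylhex-4-enoate
Conditions: MeI, K2CO3, DMF, 0 °C → rt
Reagents that add atoms: iodomethane, CI
Why: SN2 O-alkylation of the carboxylate, which is far more nucleophilic than the tertiary alcohol under carbonate.

Step 6
Reactants: 8 geraniol; 9 5-methylhex-4-enoic acid
Product: 10 (2E)-3,7-dimethylocta-2,6-dien-1-yl 5-methylhex-4-enoate
Conditions: DCC, DMAP (cat.), CH2Cl2, 0 °C → rt
Reagents that add atoms: none
Why: Steglich esterification of a primary allylic alcohol, mild enough to leave the (E)-alkene geometry intact.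

Step 7
Reactants: 10 (2E)-3,7-dimethylocta-2,6-dien-1-yl 5-methylhex-4-enoate
Product: 12 (2R,3S)-3-ethenyl-3,7-dimethyl-2-(3-methylbut-2-en-1-yl)oct-6-enoic acid, via boron enolate 11 (not isolated)
Conditions: N,N′-[(1R,2R)-1,2-diphenylethane-1,2-diyl]bis[3,5-bis(trifluoromethyl)benzenesulfonamide] (1.2 equiv), BBr3, CH2Cl2, rt, then evaporation; 10, iPr2NEt (2 equiv), CH2Cl2, −78 °C, then −20 → 4 °C; aqueous work-up
Reagents that add atoms: none
Why: Enantioselective Ireland–Claisen rearrangement of a chiral boron enolate, in which the hindered amine in CH2Cl2 should give the enolate with its CH2 substituent cis to O–B, the chair transition state with the (E)-geranyl unit (methyl axial, chain equatorial) sets the C1/C2 relative configuration, and the C2-symmetric sulfonamide ligand selects the enolate face and so the absolute configuration.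

Step 8
Reactants: 12 (2R,3S)-3-ethenyl-3,7-dimethyl-2-(3-methylbut-2-en-1-yl)oct-6-enoic acid
Product: 13 (2R,3S)-3-ethenyl-3,7-dimethyl-2-(3-methylbut-2-en-1-yl)oct-6-en-1-ol
Conditions: LiAlH4, Et2O, 0 °C → rt
Reagents that add atoms: none
Why: Hydride reduction of the carboxylic acid to the primary alcohol, which touches neither the alkenes nor the two stereocentres.

Step 9
Reactants: 13 (2R,3S)-3-ethenyl-3,7-dimethyl-2-(3-methylbut-2-en-1-yl)oct-6-en-1-ol
Product: 14 (2R,3S)-3-ethenyl-3,7-dimethyl-2-(3-methylbut-2-en-1-yl)oct-6-enal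
Conditions: Dess–Martin periodinane (DMP), NaHCO3, CH2Cl2, 0 °C → rt
Reagents that add atoms: none
Why: Buffered periodinane oxidation gives the aldehyde without enolising the α-stereocentre C2, which is shielded by the neighbouring quaternary carbon.

Step 10
Reactants: 14 (2R,3S)-3-ethenyl-3,7-dimethyl-2-(3-methylbut-2-en-1-yl)oct-6-enal; 15 methyl (triphenyl-λ5-phosphanylidene)acetate
Product: 16 methyl (2E,4S,5S)-5-ethenyl-5,9-dimethyl-4-(3-methylbut-2-en-1-yl)deca-2,8-dienoate
Conditions: 15 (1.5 equiv), toluene, 80 °C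
Reagents that add atoms: none
Why: Wittig olefination with a stabilised ylide adds C4 and C5 under neutral conditions that do not epimerise C2.

Step 11
Reactants: 16 methyl (2E,4S,5S)-5-ethenyl-5,9-dimethyl-4-(3-methylbut-2-en-1-yl)deca-2,8-dienoate
Product: 17 methyl (4R,5S)-5-ethenyl-5,9-dimethyl-4-(3-methylbut-2-en-1-yl)dec-8-enoate
Conditions: Cu(OAc)2 (5 mol %), 1,2-bis(diphenylphosphino)benzene (5 mol %), (EtO)2MeSiH, t-BuOH, toluene, rt
Reagents that add atoms: none
Why: Copper hydride-catalysed conjugate reduction saturates only the enoate, since the vinyl group and the trisubstituted alkenes are not hydrocuprated under these conditions.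

Step 12
Reactants: 17 methyl (4R,5S)-5-ethenyl-5,9-dimethyl-4-(3-methylbut-2-en-1-yl)dec-8-enoate
Product: 18 (4R,5S)-5-ethenyl-5,9-dimethyl-4-(3-methylbut-2-en-1-yl)dec-8-enoic acid
Conditions: LiOH, THF/MeOH/H2O, rt; aq. HCl to pH 3
Reagents that add atoms: lithium hydroxide, [Li+].[OH-]
Why: Saponification of an unhindered methyl ester.

Step 13
Reactants: 18 (4R,5S)-5-ethenyl-5,9-dimethyl-4-(3-methylbut-2-en-1-yl)dec-8-enoic acid; 7 methyl (2S)-2-hydroxy-2-{[(4-methoxybenzyl)oxy]methyl}-5-methylhex-4-enoate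
Product: 20 methyl (2S)-2-{[(4R,5S)-5-ethenyl-5,9-dimethyl-4-(3-methylbut-2-en-1-yl)dec-8-enoyl]oxy}-2-{[(4-methoxybenzyl)oxy]methyl}-5-methylhex-4-enoate, via acid chloride 19 (not isolated)
Conditions: 18, 1-chloro-N,N,2-trimethylprop-1-en-1-amine, CH2Cl2, 0 °C → rt; then 7, pyridine, DMAP, CH2Cl2, 40 °C
Reagents that add atoms: none
Why: The α-chloroenamine forms the acid chloride without free HCl that would add to the alkenes, and DMAP-catalysed acylation of tertiary α-hydroxy esters by acid chlorides is the usual entry to Dieckmann precursors of 5,5-disubstituted tetronic acids.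

Step 14
Reactants: 20 methyl (2S)-2-{[(4R,5S)-5-ethenyl-5,9-dimethyl-4-(3-methylbut-2-en-1-yl)dec-8-enoyl]oxy}-2-{[(4-methoxybenzyl)oxy]methyl}-5-methylhex-4-enoate
Product: 22 (5S)-3-[(2S,3S)-3-ethenyl-3,7-dimethyl-2-(3-methylbut-2-en-1-yl)oct-6-en-1-yl]-4-methoxy-5-{[(4-methoxybenzyl)oxy]methyl}-5-(3-methylbut-2-en-1-yl)furan-2(5H)-one, via potassium tetronate 21 (not isolated)
Conditions: KOtBu (2.2 equiv), THF, 0 °C → rt; then Me2SO4, DMF, 0 °C → rt
Reagents that add atoms: dimethyl sulfate, COS(=O)(=O)OC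
Why: Lacey–Dieckmann cyclisation, in which the C4 ester enolate attacks the adjacent methyl ester (5-exo-trig) to form C4–C10 and the lactone ring as its tetronate, which the hard sulfate then methylates on oxygen; C7 is quaternary and cannot epimerise.

Step 15
Reactants: 22 (5S)-3-[(2S,3S)-3-ethenyl-3,7-dimethyl-2-(3-methylbut-2-en-1-yl)oct-6-en-1-yl]-4-methoxy-5-{[(4-methoxybenzyl)oxy]methyl}-5-(3-methylbut-2-en-1-yl)furan-2(5H)-one
Product: 24 (5S)-3-[(2S,3S)-3-(2-hydroxyethyl)-3,7-dimethyl-2-(3-methylbut-2-en-1-yl)oct-6-en-1-yl]-4-methoxy-5-{[(4-methoxybenzyl)oxy]methyl}-5-(3-methylbut-2-en-1-yl)furan-2(5H)-one, via alkylborane 23 (not isolated)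
Conditions: 9-BBN (1.5 equiv), THF, 0 °C → rt; then aq. NaOAc, 30% H2O2, 0 °C → rt
Reagents that add atoms: hydrogen peroxide, OO
Why: Hydroboration–oxidation, in which 9-BBN selects the monosubstituted alkene over the three trisubstituted ones and the push–pull tetronate double bond and places boron on the terminal carbon, and buffered peroxide spares the lactone.

Step 16
Reactants: 24 (5S)-3-[(2S,3S)-3-(2-hydroxyethyl)-3,7-dimethyl-2-(3-methylbut-2-en-1-yl)oct-6-en-1-yl]-4-methoxy-5-{[(4-methoxybenzyl)oxy]methyl}-5-(3-methylbut-2-en-1-yl)furan-2(5H)-one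
Product: 25 (5S)-3-[(2S,3S)-3,7-dimethyl-2-(3-methylbut-2-en-1-yl)-3-(2-oxoethyl)oct-6-en-1-yl]-4-methoxy-5-{[(4-methoxybenzyl)oxy]methyl}-5-(3-methylbut-2-en-1-yl)furan-2(5H)-one
Conditions: DMP, NaHCO3, CH2Cl2, 0 °C → rt
Reagents that add atoms: none
Why: Periodinane oxidation of the primary alcohol to the aldehyde, whose α-carbon (the future C9) is a CH2 on quaternary C1 and carries no stereochemistry.

Step 17
Reactants: 25 (5S)-3-[(2S,3S)-3,7-dimethyl-2-(3-methylbut-2-en-1-yl)-3-(2-oxoethyl)oct-6-en-1-yl]-4-methoxy-5-{[(4-methoxybenzyl)oxy]methyl}-5-(3-methylbut-2-en-1-yl)furan-2(5H)-one; 26 phenylmagnesium bromide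
Product: 27 (5S)-3-[(2S,3S)-3-(2-hydroxy-2-phenylethyl)-3,7-dimethyl-2-(3-methylbut-2-en-1-yl)oct-6-en-1-yl]-4-methoxy-5-{[(4-methoxybenzyl)oxy]methyl}-5-(3-methylbut-2-en-1-yl)furan-2(5H)-one (both carbinol epimers)
Conditions: 26 (1.2 equiv), THF, −78 °C; aq. NH4Cl
Reagents that add atoms: none
Why: Grignard addition to the aldehyde at −78 °C outpaces attack on the vinylogous carbonate of the methyl tetronate, and the carbinol configuration is irrelevant because step 19 oxidises it.

Step 18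
Reactants: 27 (5S)-3-[(2S,3S)-3-(2-hydroxy-2-phenylethyl)-3,7-dimethyl-2-(3-methylbut-2-en-1-yl)oct-6-en-1-yl]-4-methoxy-5-{[(4-methoxybenzyl)oxy]methyl}-5-(3-methylbut-2-en-1-yl)furan-2(5H)-one
Product: 28 (5S)-5-(hydroxymethyl)-3-[(2S,3S)-3-(2-hydroxy-2-phenylethyl)-3,7-dimethyl-2-(3-methylbut-2-en-1-yl)oct-6-en-1-yl]-4-methoxy-5-(3-methylbut-2-en-1-yl)furan-2(5H)-one
Conditions: DDQ (1.3 equiv), CH2Cl2/aq. pH 7 buffer (10:1), 0 °C → rt
Reagents that add atoms: none
Why: Oxidative cleavage of the 4-methoxybenzyl ether by hydride abstraction at its electron-rich benzylic position, which is much faster than any reaction of the alkenes or of the unactivated phenyl carbinol.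

Step 19
Reactants: 28 (5S)-5-(hydroxymethyl)-3-[(2S,3S)-3-(2-hydroxy-2-phenylethyl)-3,7-dimethyl-2-(3-methylbut-2-en-1-yl)oct-6-en-1-yl]-4-methoxy-5-(3-methylbut-2-en-1-yl)furan-2(5H)-one
Product: 29 (2R)-4-[(2S,3S)-3,7-dimethyl-2-(3-methylbut-2-en-1-yl)-3-(2-oxo-2-phenylethyl)oct-6-en-1-yl]-3-methoxy-2-(3-methylbut-2-en-1-yl)-5-oxo-2,5-dihydrofuran-2-carbaldehyde
Conditions: DMP (3 equiv), NaHCO3, CH2Cl2, rt
Reagents that add atoms: none
Why: One periodinane oxidation produces both the non-enolisable C8 aldehyde and the phenyl ketone, the tetronate being masked as its methyl ether so that C4 is not attacked by the iodine reagent.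

Step 20
Reactants: 29 (2R)-4-[(2S,3S)-3,7-dimethyl-2-(3-methylbut-2-en-1-yl)-3-(2-oxo-2-phenylethyl)oct-6-en-1-yl]-3-methoxy-2-(3-methylbut-2-en-1-yl)-5-oxo-2,5-dihydrofuran-2-carbaldehyde
Product: 30 (2R)-4-[(2S,3S)-3,7-dimethyl-2-(3-methylbut-2-en-1-yl)-3-(2-oxo-2-phenylethyl)oct-6-en-1-yl]-3-hydroxy-2-(3-methylbut-2-en-1-yl)-5-oxo-2,5-dihydrofuran-2-carbaldehyde
Conditions: LiCl (5 equiv), DMSO, 50 °C; dilute aq. HCl
Reagents that add atoms: none
Why: SN2 demethylation of the vinylogous methyl ester by chloride in a dipolar aprotic solvent, the standard non-basic unmasking of methyl tetronates, which leaves the aldehyde and the ketone alone.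

Step 21
Reactants: 30 (2R)-4-[(2S,3S)-3,7-dimethyl-2-(3-methylbut-2-en-1-yl)-3-(2-oxo-2-phenylethyl)oct-6-en-1-yl]-3-hydroxy-2-(3-methylbut-2-en-1-yl)-5-oxo-2,5-dihydrofuran-2-carbaldehyde
Product: 32 (1R,3S,4R,7S)-5-benzoyl-6-hydroxy-4-methyl-3,7-bis(3-methylbut-2-en-1-yl)-4-(4-methylpent-3-en-1-yl)-8-oxabicyclo[5.2.1]decane-9,10-dione (C4–H keto tautomer; epimers at the carbinol C8 and at C9), via dilithium dianion 31 (not isolated)
Conditions: LiN(SiMe3)2 (2.2 equiv), THF (0.005 M), −78 °C; AcOH, −78 °C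
Reagents that add atoms: none
Why: The first equivalent of base gives the lithium tetronate, which keeps C4 trigonal and turns C5 and C10 into unreactive vinylogous carboxylate carbons, and the second removes a proton from C9, the only enolisable position left because C8 is a non-enolisable aldehyde on quaternary C7; the ketone enolate then adds to C8 and the dilithium aldolate is protonated cold. The closest known reaction type is the intramolecular aldol addition of a ketone lithium enolate to an aldehyde that closes a medium-sized carbocycle. The eight-membered ring C1–C2–C3–C4–C10–C7–C8–C9 closes in the 8-(enolexo)-exo-trig mode, the chain reaching the aldehyde from the only face of the planar tetronate on which C7 holds it. C8 and C9 form as a mixture that does not matter (C8 is oxidised in step 24 and C9 equilibrates there), while C4 becomes a stereocentre only on C-protonation of the bridged tetronate during the quench, where the bicycle, and therefore C7 from step 2, allows a single configuration. The step needs enolisation at C9 and bond formation at C8 in preference to six-membered closure onto C5 or C10, loss of the formyl group from C7 or intermolecular aldol reaction, and these are secured by the tetronate charge, by the absence of α-hydrogen at C8 and by high dilution at −78 °C. Ketonisation at C4 on work-up releases the strain of the bridgehead enolate and should hold the adduct against reversal.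

Step 22
Reactants: 33 3-methylbut-2-en-1-ol
Product: 34 methyl 3-methylbut-2-en-1-yl carbonate
Conditions: methyl chloroformate, pyridine, CH2Cl2, 0 °C
Reagents that add atoms: methyl chloroformate, COC(Cl)=O
Why: Acylation of a primary allylic alcohol by a chloroformate.

Step 23
Reactants: 32 (1R,3S,4R,7S)-5-benzoyl-6-hydroxy-4-methyl-3,7-bis(3-methylbut-2-en-1-yl)-4-(4-methylpent-3-en-1-yl)-8-oxabicyclo[5.2.1]decane-9,10-dione; 34 methyl 3-methylbut-2-en-1-yl carbonate
Product: 35 (1R,3S,4R,7S)-5-benzoyl-6-hydroxy-4-methyl-1,3,7-tris(3-methylbut-2-en-1-yl)-4-(4-methylpent-3-en-1-yl)-8-oxabicyclo[5.2.1]decane-9,10-dione (epimers at C8 and C9)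
Conditions: 34 (1.5 equiv), Pd(PPh3)4 (5 mol %), THF, 25 → 40 °C
Reagents that add atoms: none
Why: Tsuji–Trost allylation, in which zerovalent palladium ionises the carbonate to a prenyl–palladium cation and methoxide, the methoxide removes the doubly activated bridgehead C4–H (the only acidic C–H while C8 is still a carbinol), and the soft carbon nucleophile attacks the unhindered CH2 terminus to give the linear prenyl group in the one configuration the bicycle permits, O-allylation being reversible.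

Step 24
Reactants: 35 (1R,3S,4R,7S)-5-benzoyl-6-hydroxy-4-methyl-1,3,7-tris(3-methylbut-2-en-1-yl)-4-(4-methylpent-3-en-1-yl)-8-oxabicyclo[5.2.1]decane-9,10-dione
Product: 36 (1R,3S,4R,5R,7S)-5-benzoyl-4-methyl-1,3,7-tris(3-methylbut-2-en-1-yl)-4-(4-methylpent-3-en-1-yl)-8-oxabicyclo[5.2.1]decane-6,9,10-trione (CNP0269674.1)
Conditions: DMP (1.5 equiv), NaHCO3, CH2Cl2, 0 °C → rt; then Et3N (0.1 equiv), CH2Cl2, rt
Reagents that add atoms: none
Why: Periodinane oxidation of the β-hydroxy ketone gives the C8 ketone, and C9, now between two carbonyl groups, should equilibrate through its enol to the epimer with the benzoyl group trans to the 4-methylpent-3-enyl chain on C1.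

Compound list
1 | 2-methylidenepropane-1,3-diol | C=C(CO)CO | starting material
2 | 2-{[(4-methoxybenzyl)oxy]methyl}prop-2-en-1-ol | C=C(CO)COCc1ccc(OC)cc1 | intermediate
3 | [(2S)-2-{[(4-methoxybenzyl)oxy]methyl}oxiran-2-yl]methanol | OC[C@@]1(COCc2ccc(OC)cc2)CO1 | intermediate
4 | (2-methylprop-1-en-1-yl)magnesium bromide | CC(C)=C[Mg]Br | starting material
5 | (2R)-2-{[(4-methoxybenzyl)oxy]methyl}-5-methylhex-4-ene-1,2-diol | OC[C@@](O)(COCc1ccc(OC)cc1)CC=C(C)C | intermediate
6 | (2S)-2-hydroxy-2-{[(4-methoxybenzyl)oxy]methyl}-5-methylhex-4-enoic acid | OC(=O)[C@@](O)(COCc1ccc(OC)cc1)CC=C(C)C | intermediate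
7 | methyl (2S)-2-hydroxy-2-{[(4-methoxybenzyl)oxy]methyl}-5-methylhex-4-enoate | COC(=O)[C@@](O)(COCc1ccc(OC)cc1)CC=C(C)C | intermediate
8 | geraniol, (2E)-3,7-dimethylocta-2,6-dien-1-ol | CC(C)=CCC/C(C)=C/CO | starting material
9 | 5-methylhex-4-enoic acid | CC(C)=CCCC(=O)O | starting material
10 | (2E)-3,7-dimethylocta-2,6-dien-1-yl 5-methylhex-4-enoate | CC(C)=CCC/C(C)=C/COC(=O)CCC=C(C)C | intermediate
11 | boron enolate of 10: (4R,5R)-1,3-bis{[3,5-bis(trifluoromethyl)phenyl]sulfonyl}-2-({1-[(2E)-3,7-dimethylocta-2,6-dien-1-yloxy]-5-methylhexa-1,4-dien-1-yl}oxy)-4,5-diphenyl-1,3,2-diazaborolidine, enolate CH2 substituent cis to O–B | CC(C)=CCC/C(C)=C/CO/C(=C/CC=C(C)C)OB1N(S(=O)(=O)c3cc(cc(c3)C(F)(F)F)C(F)(F)F)[C@H](c2ccccc2)[C@@H](c2ccccc2)N1S(=O)(=O)c1cc(cc(c1)C(F)(F)F)C(F)(F)F | intermediate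
12 | (2R,3S)-3-ethenyl-3,7-dimethyl-2-(3-methylbut-2-en-1-yl)oct-6-enoic acid | CC(C)=CCC[C@](C=C)(C)[C@@H](CC=C(C)C)C(=O)O | intermediate
13 | (2R,3S)-3-ethenyl-3,7-dimethyl-2-(3-methylbut-2-en-1-yl)oct-6-en-1-ol | CC(C)=CCC[C@](C=C)(C)[C@@H](CC=C(C)C)CO | intermediate
14 | (2R,3S)-3-ethenyl-3,7-dimethyl-2-(3-methylbut-2-en-1-yl)oct-6-enal | CC(C)=CCC[C@](C=C)(C)[C@@H](CC=C(C)C)C=O | intermediate
15 | methyl (triphenyl-λ5-phosphanylidene)acetate | COC(=O)C=P(c1ccccc1)(c1ccccc1)c1ccccc1 | starting material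
16 | methyl (2E,4S,5S)-5-ethenyl-5,9-dimethyl-4-(3-methylbut-2-en-1-yl)deca-2,8-dienoate | CC(C)=CCC[C@](C=C)(C)[C@@H](CC=C(C)C)/C=C/C(=O)OC | intermediate
17 | methyl (4R,5S)-5-ethenyl-5,9-dimethyl-4-(3-methylbut-2-en-1-yl)dec-8-enoate | CC(C)=CCC[C@](C=C)(C)[C@@H](CC=C(C)C)CCC(=O)OC | intermediate
18 | (4R,5S)-5-ethenyl-5,9-dimethyl-4-(3-methylbut-2-en-1-yl)dec-8-enoic acid | CC(C)=CCC[C@](C=C)(C)[C@@H](CC=C(C)C)CCC(=O)O | intermediate
19 | (4R,5S)-5-ethenyl-5,9-dimethyl-4-(3-methylbut-2-en-1-yl)dec-8-enoyl chloride | CC(C)=CCC[C@](C=C)(C)[C@@H](CC=C(C)C)CCC(=O)Cl | intermediate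
20 | methyl (2S)-2-{[(4R,5S)-5-ethenyl-5,9-dimethyl-4-(3-methylbut-2-en-1-yl)dec-8-enoyl]oxy}-2-{[(4-methoxybenzyl)oxy]methyl}-5-methylhex-4-enoate | CC(C)=CCC[C@](C=C)(C)[C@@H](CC=C(C)C)CCC(=O)O[C@@](CC=C(C)C)(COCc1ccc(OC)cc1)C(=O)OC | intermediate
21 | potassium (5S)-3-[(2S,3S)-3-ethenyl-3,7-dimethyl-2-(3-methylbut-2-en-1-yl)oct-6-en-1-yl]-5-{[(4-methoxybenzyl)oxy]methyl}-5-(3-methylbut-2-en-1-yl)-2-oxo-2,5-dihydrofuran-4-olate | CC(C)=CCC[C@](C=C)(C)[C@@H](CC=C(C)C)CC1=C([O-])[C@](CC=C(C)C)(COCc2ccc(OC)cc2)OC1=O.[K+] | intermediate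
22 | (5S)-3-[(2S,3S)-3-ethenyl-3,7-dimethyl-2-(3-methylbut-2-en-1-yl)oct-6-en-1-yl]-4-methoxy-5-{[(4-methoxybenzyl)oxy]methyl}-5-(3-methylbut-2-en-1-yl)furan-2(5H)-one | CC(C)=CCC[C@](C=C)(C)[C@@H](CC=C(C)C)CC1=C(OC)[C@](CC=C(C)C)(COCc2ccc(OC)cc2)OC1=O | intermediate
23 | alkylborane from 22: its 3-[2-(9-borabicyclo[3.3.1]nonan-9-yl)ethyl] analogue in place of the 3-ethenyl group | CC(C)=CCC[C@](CCB1C2CCCC1CCC2)(C)[C@@H](CC=C(C)C)CC1=C(OC)[C@](CC=C(C)C)(COCc2ccc(OC)cc2)OC1=O | intermediate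
24 | (5S)-3-[(2S,3S)-3-(2-hydroxyethyl)-3,7-dimethyl-2-(3-methylbut-2-en-1-yl)oct-6-en-1-yl]-4-methoxy-5-{[(4-methoxybenzyl)oxy]methyl}-5-(3-methylbut-2-en-1-yl)furan-2(5H)-one | CC(C)=CCC[C@](CCO)(C)[C@@H](CC=C(C)C)CC1=C(OC)[C@](CC=C(C)C)(COCc2ccc(OC)cc2)OC1=O | intermediate
25 | (5S)-3-[(2S,3S)-3,7-dimethyl-2-(3-methylbut-2-en-1-yl)-3-(2-oxoethyl)oct-6-en-1-yl]-4-methoxy-5-{[(4-methoxybenzyl)oxy]methyl}-5-(3-methylbut-2-en-1-yl)furan-2(5H)-one | CC(C)=CCC[C@](CC=O)(C)[C@@H](CC=C(C)C)CC1=C(OC)[C@](CC=C(C)C)(COCc2ccc(OC)cc2)OC1=O | intermediate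
26 | phenylmagnesium bromide | Br[Mg]c1ccccc1 | starting material
27 | (5S)-3-[(2S,3S)-3-(2-hydroxy-2-phenylethyl)-3,7-dimethyl-2-(3-methylbut-2-en-1-yl)oct-6-en-1-yl]-4-methoxy-5-{[(4-methoxybenzyl)oxy]methyl}-5-(3-methylbut-2-en-1-yl)furan-2(5H)-one, both carbinol epimers | CC(C)=CCC[C@](CC(O)c1ccccc1)(C)[C@@H](CC=C(C)C)CC1=C(OC)[C@](CC=C(C)C)(COCc2ccc(OC)cc2)OC1=O | intermediate
28 | (5S)-5-(hydroxymethyl)-3-[(2S,3S)-3-(2-hydroxy-2-phenylethyl)-3,7-dimethyl-2-(3-methylbut-2-en-1-yl)oct-6-en-1-yl]-4-methoxy-5-(3-methylbut-2-en-1-yl)furan-2(5H)-one, both carbinol epimers | CC(C)=CCC[C@](CC(O)c1ccccc1)(C)[C@@H](CC=C(C)C)CC1=C(OC)[C@](CC=C(C)C)(CO)OC1=O | intermediate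
29 | (2R)-4-[(2S,3S)-3,7-dimethyl-2-(3-methylbut-2-en-1-yl)-3-(2-oxo-2-phenylethyl)oct-6-en-1-yl]-3-methoxy-2-(3-methylbut-2-en-1-yl)-5-oxo-2,5-dihydrofuran-2-carbaldehyde | CC(C)=CCC[C@](CC(=O)c1ccccc1)(C)[C@@H](CC=C(C)C)CC1=C(OC)[C@](CC=C(C)C)(C=O)OC1=O | intermediate
30 | (2R)-4-[(2S,3S)-3,7-dimethyl-2-(3-methylbut-2-en-1-yl)-3-(2-oxo-2-phenylethyl)oct-6-en-1-yl]-3-hydroxy-2-(3-methylbut-2-en-1-yl)-5-oxo-2,5-dihydrofuran-2-carbaldehyde | CC(C)=CCC[C@](CC(=O)c1ccccc1)(C)[C@@H](CC=C(C)C)CC1=C(O)[C@](CC=C(C)C)(C=O)OC1=O | intermediate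
31 | dilithium salt of 30: lithium tetronate at the C10 oxygen and lithium enolate C9=C(OLi)Ph | CC(C)=CCC[C@](C=C([O-])c1ccccc1)(C)[C@@H](CC=C(C)C)CC1=C([O-])[C@](CC=C(C)C)(C=O)OC1=O.[Li+].[Li+] | intermediate
32 | (1R,3S,4R,7S)-5-benzoyl-6-hydroxy-4-methyl-3,7-bis(3-methylbut-2-en-1-yl)-4-(4-methylpent-3-en-1-yl)-8-oxabicyclo[5.2.1]decane-9,10-dione, epimers at ring positions 5 and 6 | CC(C)=CCC[C@]1(C)[C@@H](CC=C(C)C)C[C@H]2C(=O)O[C@@](CC=C(C)C)(C(O)C1C(=O)c1ccccc1)C2=O | intermediate
33 | 3-methylbut-2-en-1-ol | CC(C)=CCO | starting material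
34 | methyl 3-methylbut-2-en-1-yl carbonate | COC(=O)OCC=C(C)C | intermediate
35 | (1R,3S,4R,7S)-5-benzoyl-6-hydroxy-4-methyl-1,3,7-tris(3-methylbut-2-en-1-yl)-4-(4-methylpent-3-en-1-yl)-8-oxabicyclo[5.2.1]decane-9,10-dione, epimers at ring positions 5 and 6 | CC(C)=CCC[C@]1(C)[C@@H](CC=C(C)C)C[C@@]2(CC=C(C)C)C(=O)O[C@@](CC=C(C)C)(C(O)C1C(=O)c1ccccc1)C2=O | intermediate
36 | (1R,3S,4R,5R,7S)-5-benzoyl-4-methyl-1,3,7-tris(3-methylbut-2-en-1-yl)-4-(4-methylpent-3-en-1-yl)-8-oxabicyclo[5.2.1]decane-6,9,10-trione | CC(C)=CCC[C@]1(C)[C@@H](CC=C(C)C)C[C@@]2(CC=C(C)C)C(=O)O[C@@](CC=C(C)C)(C(=O)[C@H]1C(=O)c1ccccc1)C2=O | target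

Total step count: 24. Longest linear sequence: 18 steps (steps 6–21, 23 and 24).

Steps most likely to fail

Step 21. The aldolate may revert to the open dianion before the quench, because the closing ring must hold the trigonal bridgehead carbon of the tetronate and the medium ring is strained. The fallback sets out from 30 and makes the closure irreversible by changing the nucleophile: TMSOTf (2.5 equiv) and Et3N in CH2Cl2 at −78 °C should give the O-trimethylsilyl tetronate that is also the trimethylsilyl enol ether of the phenyl ketone F1. Treating F1 with BF3·OEt2 in CH2Cl2 at −78 °C under high dilution (intramolecular Mukaiyama aldol addition, the oxygen at C8 being silylated as the bond forms) and then with dilute aqueous acid to remove the silyl groups returns the route at 32.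

Step 23. The prenyl unit may be transferred through its tertiary terminus (reverse prenylation) or onto the enolate oxygen instead of the bridgehead carbon. The fallback sets out from 32: allyl methyl carbonate with Pd(PPh3)4 in THF, an allylation that has no such regiochemical choice, should give the bridgehead allyl compound F2. Cross-metathesis of F2 with 2-methylbut-2-ene as solvent and the second-generation Grubbs catalyst RuCl2(=CHPh)(PCy3)(H2IMes) at 40 °C converts allyl into prenyl (the existing trisubstituted alkenes exchange degenerately) and returns the route at 35.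

Step 13. Acylation of the crowded tertiary hydroxyl of 7 may be too slow, the acid chloride being lost to ketene formation. The fallback sets out from 7 and joins the two halves through C3–C4 instead of the ester bond: Ac2O with DMAP gives the acetate F3, and LiN(SiMe3)2 in THF (−78 → 0 °C, Dieckmann cyclisation) gives the 3-unsubstituted tetronic acid F4. Three-component reductive alkylation of F4 with aldehyde 14 and the Hantzsch ester (L-proline cat., CH2Cl2, rt; Knoevenagel condensation then transfer hydrogenation) gives the 3-alkyl tetronic acid F5, and O-methylation (Me2SO4, K2CO3, acetone) returns the route at 22, bypassing steps 10 to 14.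

Further compounds
F1 | step 21 | 30 as its O-trimethylsilyl tetronate and phenyl ketone trimethylsilyl enol ether | CC(C)=CCC[C@](C=C(O[Si](C)(C)C)c1ccccc1)(C)[C@@H](CC=C(C)C)CC1=C(O[Si](C)(C)C)[C@](CC=C(C)C)(C=O)OC1=O
F2 | step 23 | (1R,3S,4R,7S)-5-benzoyl-6-hydroxy-4-methyl-3,7-bis(3-methylbut-2-en-1-yl)-4-(4-methylpent-3-en-1-yl)-1-(prop-2-en-1-yl)-8-oxabicyclo[5.2.1]decane-9,10-dione | CC(C)=CCC[C@]1(C)[C@@H](CC=C(C)C)C[C@@]2(CC=C)C(=O)O[C@@](CC=C(C)C)(C(O)C1C(=O)c1ccccc1)C2=O
F3 | step 13 | methyl (2S)-2-(acetyloxy)-2-{[(4-methoxybenzyl)oxy]methyl}-5-methylhex-4-enoate | COC(=O)[C@@](OC(C)=O)(COCc1ccc(OC)cc1)CC=C(C)C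
F4 | step 13 | (5S)-4-hydroxy-5-{[(4-methoxybenzyl)oxy]methyl}-5-(3-methylbut-2-en-1-yl)furan-2(5H)-one | O=C1C=C(O)[C@](CC=C(C)C)(COCc2ccc(OC)cc2)O1
F5 | step 13 | (5S)-3-[(2S,3S)-3-ethenyl-3,7-dimethyl-2-(3-methylbut-2-en-1-yl)oct-6-en-1-yl]-4-hydroxy-5-{[(4-methoxybenzyl)oxy]methyl}-5-(3-methylbut-2-en-1-yl)furan-2(5H)-one | CC(C)=CCC[C@](C=C)(C)[C@@H](CC=C(C)C)CC1=C(O)[C@](CC=C(C)C)(COCc2ccc(OC)cc2)OC1=O
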